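## Retrosynthetic overview

1. The target comes from its aryl TIPS ether; the side-chain carbinol (C1') comes from a chelate-controlled 1,3-syn reduction of a cis β-hydroxy enone.
2. The ring carbinol (C2–OH) comes from a C2–B bond by stereoretentive oxidation.
3. Key step: the C1–C1' and C2–B bonds are made together by an enantioselective copper-catalysed syn-borylacylation of the ring alkene of 6,7-dimethoxy-1,2-dihydronaphthalene with a protected p-coumaroyl chloride. This alkene 1,2-difunctionalisation replaces the 2-tetralone/cinnamaldehyde aldol, whose chair transition state from the cyclic enolate would favour the unwanted anti adduct.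
4. The dihydronaphthalene comes from 6,7-dimethoxy-1-tetralone; the acid chloride comes from p-coumaric acid.
5. Ring order: no ring is built. The tetralin bicycle and the phenol ring are both bought, and C1/C2 are set in the copper step, C1' by 1,3-induction.

Assumption: the facial sense of the CuCl/(R,R)-Ph-BPE catalyst in step 4 is assigned by analogy and would be confirmed on alcohol 8; the mirror-image ligand is used if the first run gives the antipode.

## Route

Step 1
Reactants: 1 6,7-dimethoxy-3,4-dihydronaphthalen-1(2H)-one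
Product: 3 6,7-dimethoxy-1,2-dihydronaphthalene, via racemic tetralol 2 (not isolated)
Conditions: NaBH4, MeOH/THF, 0 °C; then TsOH·H2O (2 mol%), PhMe, 70 °C
Reagents that add atoms: none
Why: Borohydride reduction of the aryl ketone followed by acid-catalysed E1 dehydration of the electron-rich benzylic alcohol gives the conjugated cyclic styrene, with no stereocentre left.

Step 2
Reactants: 4 (E)-3-(4-hydroxyphenyl)prop-2-enoic acid (p-coumaric acid)
Product: 5 triisopropylsilyl (E)-3-[4-(triisopropylsilyloxy)phenyl]prop-2-enoate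
Conditions: TIPSCl (2.3 equiv), imidazole (5 equiv), DMF, rt
Reagents that add atoms: chlorotriisopropylsilane, CC(C)[Si](Cl)(C(C)C)C(C)C
Why: Imidazole-promoted silylation caps both the phenol (as a base-stable aryl TIPS ether) and the acid (as a silyl ester ready for activation).

Step 3
Reactants: 5 triisopropylsilyl (E)-3-[4-(triisopropylsilyloxy)phenyl]prop-2-enoate
Product: 6 (E)-3-[4-(triisopropylsilyloxy)phenyl]prop-2-enoyl chloride
Conditions: (COCl)2 (1.2 equiv), DMF (cat.), CH2Cl2, 0 °C to rt; volatiles removed in vacuo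
Reagents that add atoms: oxalyl chloride, O=C(Cl)C(=O)Cl
Why: Silyl ester to acid chloride exchange through the Vilsmeier-type chloroiminium species runs under neutral, HCl-free conditions, so the aryl silyl ether and the E-alkene are untouched.

Step 4
Reactants: 3 6,7-dimethoxy-1,2-dihydronaphthalene; 6 (E)-3-[4-(triisopropylsilyloxy)phenyl]prop-2-enoyl chloride
Product: 7 (E)-1-[(1R,2R)-6,7-dimethoxy-2-(4,4,5,5-tetramethyl-1,3,2-dioxaborolan-2-yl)-1,2,3,4-tetrahydronaphthalen-1-yl]-3-[4-(triisopropylsilyloxy)phenyl]prop-2-en-1-one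
Conditions: CuCl (5 mol%), (R,R)-Ph-BPE (6 mol%), B2pin2 (1.1 equiv), NaOt-Bu (1.1 equiv), THF, 0 °C; 6 (1.2 equiv) added over 1 h
Reagents that add atoms: bis(pinacolato)diboron, CC1(C)OB(OC1(C)C)B1OC(C)(C)C(C)(C)O1
Why: Proposed new method: the ligated copper boryl adds syn across the cyclic styrene (four-centre migratory insertion, boron to C2, copper to benzylic C1, face chosen by the C2-symmetric bisphosphine) and the benzylic C–Cu bond is acylated by the acid chloride with retention, so acyl and boryl end cis and both ring stereocentres are set in the one enantio-determining step, the cis isomer also being the thermodynamic one (C1 group pseudoaxial away from the peri hydrogen, C2 group equatorial); the closest known reaction types are the copper-catalysed borylacylation of vinylarenes with acid chlorides, the copper-catalysed syn-aminoboration of β-substituted styrenes and the CuH-catalysed hydroacylation of vinylarenes with anhydrides.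

Step 5
Reactants: 7 (E)-1-[(1R,2R)-6,7-dimethoxy-2-(4,4,5,5-tetramethyl-1,3,2-dioxaborolan-2-yl)-1,2,3,4-tetrahydronaphthalen-1-yl]-3-[4-(triisopropylsilyloxy)phenyl]prop-2-en-1-one
Product: 8 (E)-1-[(1S,2R)-2-hydroxy-6,7-dimethoxy-1,2,3,4-tetrahydronaphthalen-1-yl]-3-[4-(triisopropylsilyloxy)phenyl]prop-2-en-1-one
Conditions: NaBO3·4H2O (3 equiv), THF/H2O 1:1, 0 °C to rt, 1 h
Reagents that add atoms: sodium perborate tetrahydrate, [Na+].[Na+].O[B-]1(O)OO[B-](O)(O)OO1
Why: Perborate oxidation of the C–B bond goes by 1,2-migration of carbon from boron to oxygen with retention, the standard way from β-boryl ketones to β-hydroxy ketones, so the cis C1/C2 relationship is kept (the C1 descriptor changes from R to S only through CIP priorities).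

Step 6
Reactants: 8 (E)-1-[(1S,2R)-2-hydroxy-6,7-dimethoxy-1,2,3,4-tetrahydronaphthalen-1-yl]-3-[4-(triisopropylsilyloxy)phenyl]prop-2-en-1-one
Product: 11 (1S,2R)-1-[(1S,2E)-1-hydroxy-3-[4-(triisopropylsilyloxy)phenyl]prop-2-en-1-yl]-6,7-dimethoxy-1,2,3,4-tetrahydronaphthalen-2-ol, via diethylboron chelate 9 (not isolated), via sodium diethylborate 10 (not isolated)
Conditions: Et2BOMe (1.2 equiv), THF/MeOH 4:1, −78 °C; NaBH4 (1.2 equiv), −78 °C, 3 h; pH 7 buffer; MeOH co-evaporation
Reagents that add atoms: none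
Why: Narasaka–Prasad reduction: borohydride attacks the boron-chelated ketone axially on the face that leads to a chair borate, away from the axial C1 aryl group, giving the 1,3-syn diol and hence the (S)-carbinol, and the chelated carbonyl is reduced 1,2 at −78 °C.

Step 7
Reactants: 11 (1S,2R)-1-[(1S,2E)-1-hydroxy-3-[4-(triisopropylsilyloxy)phenyl]prop-2-en-1-yl]-6,7-dimethoxy-1,2,3,4-tetrahydronaphthalen-2-ol
Product: 12 (1S,2R)-1-[(1S,2E)-1-hydroxy-3-(4-hydroxyphenyl)prop-2-en-1-yl]-6,7-dimethoxy-1,2,3,4-tetrahydronaphthalen-2-ol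
Conditions: TBAF (1.1 equiv), AcOH (1.1 equiv), THF, 0 °C, 30 min
Reagents that add atoms: none
Why: Fluoride-mediated desilylation cleaves the aryl silyl ether selectively, acetic acid buffering protects the acid- and base-sensitive p-hydroxycinnamyl carbinol, and no stereocentre is touched.

## Compound list

1 | 6,7-dimethoxy-3,4-dihydronaphthalen-1(2H)-one | COc1cc2c(cc1OC)C(=O)CCC2 | starting material
2 | 6,7-dimethoxy-1,2,3,4-tetrahydronaphthalen-1-ol (racemic) | COc1cc2c(cc1OC)C(O)CCC2 | intermediate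
3 | 6,7-dimethoxy-1,2-dihydronaphthalene | COc1cc2c(cc1OC)C=CCC2 | intermediate
4 | (E)-3-(4-hydroxyphenyl)prop-2-enoic acid | OC(=O)/C=C/c1ccc(O)cc1 | starting material
5 | triisopropylsilyl (E)-3-[4-(triisopropylsilyloxy)phenyl]prop-2-enoate | CC(C)[Si](C(C)C)(C(C)C)OC(=O)/C=C/c1ccc(O[Si](C(C)C)(C(C)C)C(C)C)cc1 | intermediate
6 | (E)-3-[4-(triisopropylsilyloxy)phenyl]prop-2-enoyl chloride | O=C(Cl)/C=C/c1ccc(O[Si](C(C)C)(C(C)C)C(C)C)cc1 | intermediate
7 | (E)-1-[(1R,2R)-6,7-dimethoxy-2-(4,4,5,5-tetramethyl-1,3,2-dioxaborolan-2-yl)-1,2,3,4-tetrahydronaphthalen-1-yl]-3-[4-(triisopropylsilyloxy)phenyl]prop-2-en-1-one (acyl and boryl cis) | COc1cc2c(cc1OC)[C@H](C(=O)/C=C/c1ccc(O[Si](C(C)C)(C(C)C)C(C)C)cc1)[C@H](B1OC(C)(C)C(C)(C)O1)CC2 | intermediate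
8 | (E)-1-[(1S,2R)-2-hydroxy-6,7-dimethoxy-1,2,3,4-tetrahydronaphthalen-1-yl]-3-[4-(triisopropylsilyloxy)phenyl]prop-2-en-1-one | COc1cc2c(cc1OC)[C@H](C(=O)/C=C/c1ccc(O[Si](C(C)C)(C(C)C)C(C)C)cc1)[C@H](O)CC2 | intermediate
9 | (E)-1-[(1S,2R)-2-(diethylboryloxy)-6,7-dimethoxy-1,2,3,4-tetrahydronaphthalen-1-yl]-3-[4-(triisopropylsilyloxy)phenyl]prop-2-en-1-one (boron chelated by the ketone) | COc1cc2c(cc1OC)[C@H](C(=O)/C=C/c1ccc(O[Si](C(C)C)(C(C)C)C(C)C)cc1)[C@H](OB(CC)CC)CC2 | intermediate
10 | sodium cyclic diethylborate of diol 11 (boron bridging the C2 and C1' oxygens) | COc1cc2c(cc1OC)[C@@H]3[C@H](/C=C/c1ccc(O[Si](C(C)C)(C(C)C)C(C)C)cc1)O[B-](CC)(CC)O[C@@H]3CC2.[Na+] | intermediate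
11 | (1S,2R)-1-[(1S,2E)-1-hydroxy-3-[4-(triisopropylsilyloxy)phenyl]prop-2-en-1-yl]-6,7-dimethoxy-1,2,3,4-tetrahydronaphthalen-2-ol | COc1cc2c(cc1OC)[C@H]([C@@H](O)/C=C/c1ccc(O[Si](C(C)C)(C(C)C)C(C)C)cc1)[C@H](O)CC2 | intermediate
12 | (1S,2R)-1-[(1S,2E)-1-hydroxy-3-(4-hydroxyphenyl)prop-2-en-1-yl]-6,7-dimethoxy-1,2,3,4-tetrahydronaphthalen-2-ol | COc1cc2c(cc1OC)[C@H]([C@@H](O)/C=C/c1ccc(O)cc1)[C@H](O)CC2 | target

## Step count and risk

Total steps: 7. Longest linear sequence: 6 (steps 2 to 7 from 4; 5 steps from 1).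

The three steps most likely to fail:

**Step 4.** The copper boryl may add in conjugate fashion to the enoyl chloride 6 or to the enone of 7. Insertion into the electron-rich alkene may be slow, and ee and dr are unproven.
Fallback, setting out from 3 and coming back at 7: 3 is borylacylated under the same copper catalysis with acetyl chloride, a saturated acid chloride with no Michael acceptor. This gives the methyl ketone 1-[(1R,2R)-6,7-dimethoxy-2-(4,4,5,5-tetramethyl-1,3,2-dioxaborolan-2-yl)-1,2,3,4-tetrahydronaphthalen-1-yl]ethan-1-one F1. Separately, 4-hydroxybenzaldehyde is silylated (TIPSCl, imidazole, DMF) to 4-(triisopropylsilyloxy)benzaldehyde F2. An amine-catalysed Claisen–Schmidt condensation of F1 with F2 (pyrrolidine 30 mol%, AcOH 30 mol%, CH2Cl2, rt to 40 °C; the enamine forms on the unhindered methyl side) then builds the E-enone after the copper step and returns to 7.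

**Step 5.** The basic oxidant may epimerise C1, dehydrate the β-hydroxy ketone (E1cB) or epoxidise the enone.
Fallback, setting out from 7 and coming back at 8: the order of redox events is changed. Luche reduction of 7 (NaBH4, CeCl3·7H2O, MeOH, −40 °C) gives the boryl allylic alcohol (E)-1-[(1R,2R)-6,7-dimethoxy-2-(4,4,5,5-tetramethyl-1,3,2-dioxaborolan-2-yl)-1,2,3,4-tetrahydronaphthalen-1-yl]-3-[4-(triisopropylsilyloxy)phenyl]prop-2-en-1-ol F3 as both carbinol epimers, with no enolisable centre left. NaBO3·4H2O then gives the diol (1S,2R)-1-[(2E)-1-hydroxy-3-[4-(triisopropylsilyloxy)phenyl]prop-2-en-1-yl]-6,7-dimethoxy-1,2,3,4-tetrahydronaphthalen-2-ol F4 as both carbinol epimers. MnO2 (CH2Cl2, rt) re-oxidises only the allylic hydroxyl and returns 8 under neutral conditions.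

**Step 6.** Syn selectivity may be eroded by the α-aryl group, and some conjugate reduction is possible.
Fallback, setting out from 8 and coming back at 11: the carbinol is made on purpose with the opposite sense and then inverted. Evans–Saksena reduction (Me4NBH(OAc)3, MeCN/AcOH, −30 °C; intramolecular hydride delivery) gives the 1,3-anti diol (1S,2R)-1-[(1R,2E)-1-hydroxy-3-[4-(triisopropylsilyloxy)phenyl]prop-2-en-1-yl]-6,7-dimethoxy-1,2,3,4-tetrahydronaphthalen-2-ol F5. Mitsunobu esterification of the more reactive allylic hydroxyl (PPh3, DIAD, 4-nitrobenzoic acid, PhMe, −20 °C) gives the inverted ester (1S,2E)-1-[(1S,2R)-2-hydroxy-6,7-dimethoxy-1,2,3,4-tetrahydronaphthalen-1-yl]-3-[4-(triisopropylsilyloxy)phenyl]prop-2-en-1-yl 4-nitrobenzoate F6. K2CO3 in MeOH at 0 °C cleaves the ester to 11.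

## Further compounds

F1 | step 4 | 1-[(1R,2R)-6,7-dimethoxy-2-(4,4,5,5-tetramethyl-1,3,2-dioxaborolan-2-yl)-1,2,3,4-tetrahydronaphthalen-1-yl]ethan-1-one | COc1cc2c(cc1OC)[C@H](C(C)=O)[C@H](B1OC(C)(C)C(C)(C)O1)CC2
F2 | step 4 | 4-(triisopropylsilyloxy)benzaldehyde | O=Cc1ccc(O[Si](C(C)C)(C(C)C)C(C)C)cc1
F3 | step 5 | (E)-1-[(1R,2R)-6,7-dimethoxy-2-(4,4,5,5-tetramethyl-1,3,2-dioxaborolan-2-yl)-1,2,3,4-tetrahydronaphthalen-1-yl]-3-[4-(triisopropylsilyloxy)phenyl]prop-2-en-1-ol (both carbinol epimers) | COc1cc2c(cc1OC)[C@H](C(O)/C=C/c1ccc(O[Si](C(C)C)(C(C)C)C(C)C)cc1)[C@H](B1OC(C)(C)C(C)(C)O1)CC2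
F4 | step 5 | (1S,2R)-1-[(2E)-1-hydroxy-3-[4-(triisopropylsilyloxy)phenyl]prop-2-en-1-yl]-6,7-dimethoxy-1,2,3,4-tetrahydronaphthalen-2-ol (both carbinol epimers) | COc1cc2c(cc1OC)[C@H](C(O)/C=C/c1ccc(O[Si](C(C)C)(C(C)C)C(C)C)cc1)[C@H](O)CC2
F5 | step 6 | (1S,2R)-1-[(1R,2E)-1-hydroxy-3-[4-(triisopropylsilyloxy)phenyl]prop-2-en-1-yl]-6,7-dimethoxy-1,2,3,4-tetrahydronaphthalen-2-ol | COc1cc2c(cc1OC)[C@H]([C@H](O)/C=C/c1ccc(O[Si](C(C)C)(C(C)C)C(C)C)cc1)[C@H](O)CC2
F6 | step 6 | (1S,2E)-1-[(1S,2R)-2-hydroxy-6,7-dimethoxy-1,2,3,4-tetrahydronaphthalen-1-yl]-3-[4-(triisopropylsilyloxy)phenyl]prop-2-en-1-yl 4-nitrobenzoate | COc1cc2c(cc1OC)[C@H]([C@@H](OC(=O)c1ccc(cc1)[N+](=O)[O-])/C=C/c1ccc(O[Si](C(C)C)(C(C)C)C(C)C)cc1)[C@H](O)CC2
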